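**Questions.** Answer 3 questions on 4 flasks.

| flask | X | Z | G | remark | time |
|---|---|---|---|---|---|
| beta | 10 mM | 14 mM | 10 mM | run made earlier |  |
| theta | 10 mM | 34 mM | 10 mM | run made earlier |  |
| delta | 9.5 mM | 18 mM | 10 mM | run made earlier |  |
| elm | 10 mM | 18.0 mM | 10.0 mM |  | 4.0 h |
| larch | 6.0 mM | 50.0 mM | 10.0 mM |  | 4.0 h |
| oak | 10 mM | 50.0 mM | 10.0 mM |  | 4.0 h |
| ash | 6.0 mM | 18.0 mM | 10.0 mM |  | 4.0 h |

| run | time / h | E / % | X / % |
|---|---|---|---|
| beta | 0.417 | 24 | 60 |
| beta | 0.833 | 39 | 42 |
| beta | 1.33 | 47 | 33 |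
| beta | 1.50 | 49 | 29 |
| beta | 2.00 | 54 | 23 |
| beta | 2.50 | 55 | 16 |
| beta | 3.00 | 56 | 15 |
| theta | 0.167 | 30 | 63 |
| theta | 0.417 | 49 | 36 |
| theta | 0.833 | 53 | 18 |
| theta | 1.33 | 63 | 8 |
| theta | 1.50 | 64 | 10 |
| theta | 2.00 | 64 | 5 |
| theta | 3.00 | 67 | 5 |
| delta | 0.500 | 31 | 48 |
| delta | 1.00 | 50 | 29 |
| delta | 1.50 | 55 | 19 |
| delta | 2.50 | 63 | 14 |
| delta | 3.00 | 65 | 8 |

(readings scatter by 1.5 percentage points)

* the flasks by amount of E, in percent of the X charged, highest first, at 4.0 h (elm / larch / oak / ash)
* the amount of E, in percent of the X charged of the flask you put first, at 4.0 h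
* the amount of E, in percent of the X charged of the flask you put last, at 4.0 h

- a species is counted by the X in it: one Q counts as two
- reactions considered so far: X + Z <-> G + E; E + Z <-> G + D; D + Z <-> G + J; J + Z <-> G + L; 2 X -> Q

**Rung constant.** Read one number from the runs: the D standing per E at equal cZ and cG, the stepwise equilibrium constant, taken alike for each rung up to L. Each rung uses a Z and frees a G, so reckon with cZ/cG at the end.

**Upper bound.** In theta at 3.00 h, E and X leave 28.0% unaccounted for. Count the whole as D, and the constant is at most 0.429.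

**Lower bound.** Q grows while X stands, and X falls sooner in theta, to 63% at 0.167 h, than in beta, to 60% at 0.417 h. Scale the missing part of beta by cZ: Q in theta is at most 11.9%. In theta the rest stands on D, J and L, so spread it over the rungs in equal steps: D per E is then at least the rest divided by E plus the rest. The end cZ/cG in theta is at most what the rest gives when counted as D, because J and L use more Z and free more G, so the constant is at least 0.160.

**Tightening.** The bounds lie 0.428 powers of ten apart. Take the middle in logarithms: 0.262.

**Larch last.** Allow two Z per X. Larch then ends at cZ/cG of 1.73, the highest. Multiply by the constant to get the step p. E holds one part in one plus p plus its square plus its cube. Take off the ceiling on Q in larch, 4.87%. The bracket runs from 35.2% to 69.3%, with the middle at 54.4%.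

**Forecast.** The forecast gives ash > elm > oak > larch, top 71% and low 60%, inside this bracket, on the ground “Oak and larch lose less to Q but more to D”.

**Result.** The flasks give ash > elm > oak > larch, with ash at 67.9% and larch at 49.8%, inside the bracket.

    X + Z ⇌ G + E (K = 15.0, k = 0.0203 M⁻¹ s⁻¹)
    E + Z ⇌ G + D (K = 0.235, k = 0.0114 M⁻¹ s⁻¹)
    D + Z ⇌ G + J (K = 0.260, k = 0.0205 M⁻¹ s⁻¹)
    J + Z ⇌ G + L (K = 0.490, k = 0.00872 M⁻¹ s⁻¹)
    2 X → Q (k = 0.00577 M⁻¹ s⁻¹)

**Rungs balanced.** In ash, the forward half-life of E toward D at charged concentrations is 0.94 h, short against 4.0 h. In larch, the step from D to J has 94% of its turnover behind it at 2.00 h, and E still stands at 49.5% at 40.0 h.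

**Neighbour flask.** Take larch with 25 mM of G: cZ/cG falls to 1.03, and the same constant gives 69.8% of E. That flask gives 64.0%.

All runs were generated by integration from invented constants; noise was put on by code.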